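The constants are made up; the rest is arithmetic.

Two questions stand here, and both ask for one factor: how much faster this flask makes product, at the same conversion, when more free catalyst goes in.

starting material 11 mM; free catalyst 0.26 mol%

    starting material + free catalyst → catalyst intermediate A (k1 = 8700 L mol⁻¹ s⁻¹)
    catalyst intermediate A ⇌ catalyst intermediate B (K2 = 2.7, k2 = 8.2 s⁻¹)
    catalyst intermediate B ⇌ free catalyst + product (K3 = 0.055 M, k3 = 12 s⁻¹)
    catalyst intermediate A → spent catalyst (k4 = 0.021 s⁻¹)

- factor on the rate of making product when 30% of the starting material are converted if free catalyst is charged twice over
- factor on the rate when 30% of the starting material are converted if free catalyst is charged at 1.2 mol% instead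

- My first guess is that the rate follows the charge, which gives a factor of 2 for the doubled charge and 4.62 for 1.2 mol%.
- My objection is that catalyst intermediate A leaks into spent catalyst. The leak looks harmless, since the step on to catalyst intermediate B is 390 times faster, but each catalyst goes round many times and risks the leak on every round.
- So I count per round. Of what reaches catalyst intermediate B, a share of 79.8% goes on to product and the rest returns, so each catalyst intermediate A feeds product at 6.54 s⁻¹.
- The leak over that flow is the loss per turnover, the spent catalyst formed per product formed: 0.321%. Its inverse, 312, is the usual turnover number.
- But product can take free catalyst back. Taking product as the converted amount, that runs at 0.720 s⁻¹ per free catalyst, against 67.0 s⁻¹ for starting material, so I drop it.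
- At 30% conversion the loss per turnover makes 0.0106 mM of spent catalyst. This amount follows the product made, not the charge, so I subtract it from each charge.
- That leaves 0.0180 mM of working catalyst in the flask as charged, 0.0466 mM in the doubled flask and 0.121 mM in the flask with 1.2 mol%.
- Can I still compare rates through working catalyst? At equal conversion the starting material is equal, so I expect working catalyst to divide among its forms alike. My factors are 2.59 and 6.72.
- The forecast reads 2.6 and 6.7, with the words “the rate rises more than proportionally to the charge”.
- The simulation gives 2.59 and 6.74.

In the flask with 0.26 mol%, the leak into spent catalyst runs at 1.3 min⁻¹ per catalyst intermediate A against 490 min⁻¹ for the step on to catalyst intermediate B, and the loss per turnover puts spent catalyst at 37.0% of the charge at 30% conversion, where the reading is 36.8%. In the flask with 1.2 mol% it puts spent catalyst at 8.02% against a reading of 7.81%, and in the flask with 0.26 mol% it puts the final product at 81.0% of the starting material charged, against a reading of 80.6% after 150 min.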